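## Analysis of the target

The target 25 is an ether of two 2-(2-phenylethyl)chromone units. One unit is flat: a 7-methoxychromone whose benzo ring (ring A) carries the ether oxygen at C6. The other is a 5,6,7,8-tetrahydrochromone in which a 4-pyranone (ring C) is fused through C4a=C8a to a carbocycle (ring B) with oxygen on each sp3 carbon: free hydroxyls at C5, C6 and C7 and the aryl ether at C8. The four stereocentres are contiguous, (5S,6R,7S,8S), with the relations 5,6-trans, 6,7-trans, 7,8-cis and therefore 5,8-cis. Ring B is fragile: two eliminations would give an aromatic chromone, the C5 carbinol sits on the carbon next to the enol-ether-like C4a=C8a bond and can ionise in acid, and the pyranones add nucleophiles under strong base. The synthesis is hard because four adjacent oxygenated centres must be set on a ring that tends to aromatise, O8 must be told apart from three similar secondary hydroxyls, and a secondary alkyl aryl ether must be made with defined configuration next to the pyranone. The strategy rests on ring B: C5 and C8 both hang on the C4a=C8a bond, so C5–C4a–C8a–C8 is a latent 1,4-dioxygenated diene and C6–C7 a latent E-alkene, and the 5,8-cis / 6,7-trans / 7,8-cis pattern is that of an endo [4+2] adduct.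

## Retrosynthetic reasoning

**Aryl ether.** The bond between O8 and C6 of ring A is cut, which leads from 25 through its protected forms 24 and 23 to alcohol 17 and bromide 22. The C8–O bond is left alone because the cycloaddition already delivers C8 with the right configuration; a coupling that uses the alcohol as nucleophile cannot invert it. A displacement at C8 would need the 8-epimer and would compete with elimination towards the aromatic chromone. The forward reaction must arylate a hindered secondary alcohol under base, so O5, O6 and O7 must carry base-stable groups.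

**Protecting-group pattern.** Alcohol 17 is traced to triol 16 and this to diacetate 15. Acetates cannot be carried through a basic coupling, since the acetyl group on O7 would shift to the cis-related O8. They are therefore exchanged for a cyclic diacetal that selects the trans-diequatorial 6,7-diol and leaves O8 free in one operation. O5 keeps a tert-butyldiphenylsilyl ether, which withstands the acid used on the way.

**C6–O and C7–O.** The two acetate C–O bonds of 15 are replaced by C–acetyl bonds in diketone 14. Carbonyl groups are what a dienophile needs, and the oxidative rearrangement that turns them into esters proceeds with retention, so C6 and C7 can be set as carbon stereocentres.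

**Ring B (key disconnection).** The bonds C5–C6 and C7–C8 of 14 are cut together. This leaves dienol 13 and the symmetric dienophile 12, and 13 is the photoenol of aldehyde 11. No other cut sets all four stereocentres in one step or starts from a pyranone with only two one-carbon substituents. It also differentiates O8 (free hydroxyl) from O5 (silyl ether) by construction. The aldehyde must sit on the pyranone carbon next to the ring oxygen, so that the metal-bound hydroxyl ends at C8 and directs the neighbouring acetyl group to C7.

**Aldehyde 11.** The formyl group is masked as the diethyl acetal of 10 until the end. The silyloxymethyl group comes from alcohol 9, and its carbon (the future C5) from iodide 8 by cross-coupling. Silylation precedes acetal hydrolysis because a free hydroxymethyl group next to the aldehyde would close to a lactol.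

**Pyranone ring of 8.** In pyranone numbering the bonds C5–C6 and O1–C2 are cut, which gives iodo enaminone 5 and acid chloride 6 by way of diketone 7. Two other routes to 8 were set aside. Iodination of a finished pyranone would have to choose between C3 and C5. Electrophilic cyclisation of an enol-ether ynone would need the ether oxygen cis to the acyl group, whereas enol ethers made from β-keto esters are formed trans. Ring closure by addition–elimination does not depend on alkene geometry.

**Iodo enaminone 5.** Iodine is introduced into enaminone 4 at its only nucleophilic carbon. Enaminone 4 comes from ynone 3 by conjugate addition of a secondary amine, and 3 from alkyne 1 and amide 2.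

**Ring A bromide 22.** The pyranone ring is cut to diketone 21, which comes from bromo ketone 19 and ester 20. Compound 19 is the bromination product of paeonol 18; the position para to the phenol becomes C6 of the chromone.

## Alternatives that were turned down

**Alternative 1: enzymatic dearomatisation of a flat chromone.**
- Disconnection: the C7–O and C8–O bonds are cut and ring B is traced to the benzo ring of 2-(2-phenylethyl)chromone A2.
- Key step: a Rieske-type arene dioxygenase in whole cells cis-dihydroxylates C7 and C8 to give the dihydrodiol A1.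
- For it: A2 is two steps from simple materials, so this is the shortest entry and is stronger than the chosen route on step economy. Epoxidation of the C5=C6 bond of A1 anti to the diol and opening at C5 would give the right relative configuration.
- Against it: these enzymes prefer ordinary arenes, and A2 offers the monosubstituted phenyl ring of its side chain as the more likely site. Acceptance of the electron-poor benzo ring and the absolute sense are both unknown. A1 rearomatises easily. Nothing distinguishes O8 from O7 in a cis-diol, so selective arylation at O8 would cost several protecting-group steps.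
- Comparison: the chosen route gives O8 as the only free hydroxyl and does not depend on an enzyme accepting an unusual substrate.

**Alternative 2: organochromium closure of C4a–C5 on a sugar-derived chain.**
- Disconnection: the C4a–C5 bond is cut. C6, C7 and C8 come from a pentose of the chiral pool, with the aryl ether already in place in the open-chain iodo aldehyde A4.
- Key step: an intramolecular Nozaki–Hiyama–Kishi reaction (divalent chromium, nickel co-catalyst) joins the C4a iodide to the C5 aldehyde and gives the bis(methoxymethyl) ether A3 of the target.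
- For it: the ring closure is a well-precedented reaction type, three centres are bought, and the aryl ether can be made early on an unhindered acyclic carbinol. On these points it is stronger than the chosen route.
- Against it: C5 is created in the closure with no reliable control of the 5,6-trans relation. A4 is an α-alkoxy aldehyde with an aryloxy group next to the pyranone, so it is prone to epimerisation and elimination. The pyranone must be built on the sugar chain in a long linear sequence. The methoxymethyl ethers need acid at the end, on the ionisable triol.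
- Comparison: the chosen route sets all four centres, including C5, in one step and reaches the cycloaddition precursor in seven steps. Its price is an unproven key step.

**Alternative 3: ring-closing metathesis at C6=C7.**
- Disconnection: the C6–C7 bond is cut, leading to diene A6 with one vinyl carbinol on each of the two pyranone carbons.
- Key step: the second-generation Grubbs catalyst closes ring B with loss of the two terminal methylene groups and gives the cis-5,8-dioxygenated dihydrochromone A5.
- For it: metathesis to a cyclohexene is reliable, and the aryl ether is again made before ring closure. On precedent it is stronger than the chosen route.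
- Against it: C5 and C8 must be set by two separate asymmetric vinyl additions. The 6,7-trans diol must then come from epoxidation anti to both substituents and opening at C7 rather than C6. The two ends of the epoxide differ only in remote groups (silyl ether versus aryl ether), so the regiochemistry of opening, which decides between the target and a diastereomer, is not controlled.
- Comparison: in the chosen route the E geometry of the dienophile fixes the 6,7-trans relation, and the endo rule ties it to C5 and C8.

Key step: step 8

Remark (absolute sense of step 8): which enantiomer of the chiral diol gives the (5R,6S,7S,8S) adduct cannot be derived with certainty for this new diene; TADDOL is to be used as the enantiomer that proves to deliver this configuration.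

Remark (numbering): conjugate bases formed by deprotonation in the flask (acetylide, enolates, alkoxides) are treated as forms of the numbered compound and not as separate compounds.

## Route

Step 1
Reactants: 1 3,3-diethoxyprop-1-yne; 2 N-methoxy-N-methylacetamide
Product: 3 5,5-diethoxypent-3-yn-2-one
Conditions: n-BuLi, THF, −78 °C; then 2, −78 → 0 °C; aq. NH4Cl
Reagents that add atoms: none
Why: Weinreb ketone synthesis: the lithium acetylide of 1 adds once to the amide because the chelated tetrahedral adduct survives until work-up; the acetal is inert to the base.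

Step 2
Reactants: 3 5,5-diethoxypent-3-yn-2-one
Product: 4 (E)-5,5-diethoxy-4-(pyrrolidin-1-yl)pent-3-en-2-one
Conditions: pyrrolidine (1.05 equiv), EtOH, 0 °C → rt
Reagents that add atoms: pyrrolidine, C1CCNC1
Why: Conjugate (aza-Michael) addition of a secondary amine to an ynone takes place only at the β-carbon and should give the push-pull enaminone as the E isomer; the geometry has no consequence later.

Step 3
Reactants: 4 (E)-5,5-diethoxy-4-(pyrrolidin-1-yl)pent-3-en-2-one
Product: 5 (Z)-5,5-diethoxy-3-iodo-4-(pyrrolidin-1-yl)pent-3-en-2-one (amino group trans to acetyl)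
Conditions: N-iodosuccinimide, CH2Cl2, 0 °C, dark
Reagents that add atoms: N-iodosuccinimide, O=C1CCC(=O)N1I
Why: Electrophilic iodination of an enaminone occurs at its only nucleophilic carbon, between the carbonyl and the amino carbon, which places iodine at the future C3 of the pyranone (C4a of ring B) without any regiochemical choice.

Step 4
Reactants: 5 (Z)-5,5-diethoxy-3-iodo-4-(pyrrolidin-1-yl)pent-3-en-2-one; 6 3-phenylpropanoyl chloride
Product: 8 2-(diethoxymethyl)-3-iodo-6-(2-phenylethyl)-4H-pyran-4-one, via iodo enaminone diketone 7 (not isolated)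
Conditions: LiN(SiMe3)2 (2.2 equiv), THF, −78 °C; 6, −78 → −20 °C; then AcOH, 50 °C
Reagents that add atoms: none
Why: Claisen-type acylation of the kinetic methyl-ketone enolate of a vinylogous amide by an acid chloride, then acid-induced addition–elimination of the enol oxygen at the amino-bearing carbon with loss of pyrrolidine (the enaminone route to 4-pyranones). Ring closure does not depend on alkene geometry, and the weak acid is chosen to avoid C-protonation and loss of iodine.

Step 5
Reactants: 8 2-(diethoxymethyl)-3-iodo-6-(2-phenylethyl)-4H-pyran-4-one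
Product: 9 2-(diethoxymethyl)-3-(hydroxymethyl)-6-(2-phenylethyl)-4H-pyran-4-one
Conditions: Bu3SnCH2OH, Pd(PPh3)4 (cat.), 1,4-dioxane, 100 °C
Reagents that add atoms: (tributylstannyl)methanol, CCCC[Sn](CCCC)(CCCC)CO
Why: Stille coupling of an α-iodo enone with (tributylstannyl)methanol transfers the hydroxymethyl group in preference to butyl; the acetal and the pyranone are inert to zerovalent palladium.

Step 6
Reactants: 9 2-(diethoxymethyl)-3-(hydroxymethyl)-6-(2-phenylethyl)-4H-pyran-4-one
Product: 10 3-[(tert-butyldiphenylsilyloxy)methyl]-2-(diethoxymethyl)-6-(2-phenylethyl)-4H-pyran-4-one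
Conditions: t-BuPh2SiCl, imidazole, DMF, rt
Reagents that add atoms: tert-butyl(chloro)diphenylsilane, CC(C)(C)[Si](Cl)(c1ccccc1)c1ccccc1
Why: Silylation of a primary alcohol; the tert-butyldiphenylsilyl ether is chosen because it must survive the acetal hydrolysis of step 7 and the acidic steps 11 and 15, which a tert-butyldimethylsilyl ether would not.

Step 7
Reactants: 10 3-[(tert-butyldiphenylsilyloxy)methyl]-2-(diethoxymethyl)-6-(2-phenylethyl)-4H-pyran-4-one
Product: 11 3-[(tert-butyldiphenylsilyloxy)methyl]-4-oxo-6-(2-phenylethyl)-4H-pyran-2-carbaldehyde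
Conditions: p-TsOH·H2O (cat.), acetone/H2O (10:1), 50 °C
Reagents that add atoms: water, O
Why: Acid-catalysed acetal hydrolysis; the primary tert-butyldiphenylsilyl ether is stable to catalytic sulfonic acid, and silylation before this step prevents lactol formation between the formyl and hydroxymethyl groups.

Step 8
Reactants: 11 3-[(tert-butyldiphenylsilyloxy)methyl]-4-oxo-6-(2-phenylethyl)-4H-pyran-2-carbaldehyde; 12 (E)-hex-3-ene-2,5-dione
Product: 14 (5R,6S,7S,8S)-6,7-diacetyl-5-(tert-butyldiphenylsilyloxy)-8-hydroxy-2-(2-phenylethyl)-5,6,7,8-tetrahydro-4H-chromen-4-one, via pyranone dienol 13 (not isolated)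
Conditions: Ti(OiPr)4 (1.0 equiv), TADDOL (1.1 equiv, enantiomer chosen to give 14), 12 (3 equiv), toluene, degassed, hν (365 nm LED), −20 °C; aq. NaHCO3
Reagents that add atoms: none
Why: Proposed new method: excitation of the titanium-bound formyl group (n,π*) leads to 1,5-hydrogen transfer from the CH2OSi group through a six-membered transition state, and the biradical relaxes to the ground-state dienol 13, in which the C4a–C8a bond is the central single bond; the isomer with the hydroxyl inside returns to 11 by a thermal 1,5-shift, and the silyloxy group stays outside because inside it would collide with H-8. The closest known reaction type is the photoenolisation/Diels–Alder reaction of 2-alkylbenzaldehydes with enones, including its enantioselective form with Ti(OiPr)4 and a chiral diol; what is new is the 4-pyranone in place of the benzene ring. Ring B is closed by an intermolecular suprafacial [4+2] cycloaddition that forms C5–C6 and C7–C8 and restores the pyranone. C5 and C8 (cis) follow from the outside position of both oxygen groups on the diene, C6 and C7 (trans) from the E geometry of 12, and C7 relative to C8 (cis) from the endo position of the acetyl group that is tied to O8 through tetravalent titanium. The absolute configuration of all four centres comes from the TADDOL ligand on titanium, which shields one face of the bound dienol. The step needs endo selectivity for the bridged acetyl group and one diene face; both are secured by the dienol hydroxyl, the only group of the diene that binds titanium covalently, and the C2 symmetry of 12 removes any regiochemical question. The low aromatic stabilisation of a 4-pyranone should make the dienol easier to reach than from a benzaldehyde.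

Step 9
Reactants: 14 (5R,6S,7S,8S)-6,7-diacetyl-5-(tert-butyldiphenylsilyloxy)-8-hydroxy-2-(2-phenylethyl)-5,6,7,8-tetrahydro-4H-chromen-4-one
Product: 15 (5S,6S,7R,8S)-5-(tert-butyldiphenylsilyloxy)-8-hydroxy-4-oxo-2-(2-phenylethyl)-5,6,7,8-tetrahydro-4H-chromene-6,7-diyl diacetate
Conditions: mCPBA (6 equiv), NaHCO3, CH2Cl2, rt → 40 °C
Reagents that add atoms: 3-chloroperbenzoic acid, OOC(=O)c1cccc(Cl)c1
Why: Twofold Baeyer–Villiger oxidation: in each methyl ketone the secondary ring carbon migrates in preference to methyl and with retention, so the acetyl groups become acetates without change at C6 and C7 (the descriptors change only by priority); the buffer suppresses retro-aldol cleavage and β-elimination.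

Step 10
Reactants: 15 (5S,6S,7R,8S)-5-(tert-butyldiphenylsilyloxy)-8-hydroxy-4-oxo-2-(2-phenylethyl)-5,6,7,8-tetrahydro-4H-chromene-6,7-diyl diacetate
Product: 16 (5S,6S,7S,8S)-5-(tert-butyldiphenylsilyloxy)-6,7,8-trihydroxy-2-(2-phenylethyl)-5,6,7,8-tetrahydro-4H-chromen-4-one
Conditions: K2CO3 (cat.), MeOH, 0 °C
Reagents that add atoms: none
Why: Mild base-catalysed transesterification removes both acetates; with catalytic carbonate at 0 °C the hindered silyl ether and the pyranone should be left alone.

Step 11
Reactants: 16 (5S,6S,7S,8S)-5-(tert-butyldiphenylsilyloxy)-6,7,8-trihydroxy-2-(2-phenylethyl)-5,6,7,8-tetrahydro-4H-chromen-4-one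
Product: 17 6,7-O-[(2S,3S)-2,3-dimethoxybutane-2,3-diyl] acetal of 16, (5S,6S,7R,8S), trans-fused dioxane with both methoxy groups axial, 8-OH free
Conditions: butane-2,3-dione, HC(OMe)3, camphorsulfonic acid (cat.), MeOH, 60 °C
Reagents that add atoms: butane-2,3-dione, CC(=O)C(C)=O; trimethyl orthoformate, COC(OC)OC
Why: Butane-2,3-diacetal formation is under thermodynamic control and selects the trans-diequatorial 6,7-diol over the cis-7,8 pair, as with cyclohexene triols of the shikimate type, so only O8 stays free; the two new acetal centres are fixed by the anomeric effect.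

Step 12
Reactants: 18 paeonol, 1-(2-hydroxy-4-methoxyphenyl)ethanone
Product: 19 1-(5-bromo-2-hydroxy-4-methoxyphenyl)ethanone
Conditions: N-bromosuccinimide, MeCN, 0 °C → rt
Reagents that add atoms: N-bromosuccinimide, O=C1CCC(=O)N1Br
Why: Electrophilic bromination of the activated arene goes para to the phenolic hydroxyl and ortho to methoxy, the position that becomes C6 of the chromone.

Step 13
Reactants: 19 1-(5-bromo-2-hydroxy-4-methoxyphenyl)ethanone; 20 ethyl 3-phenylpropanoate
Product: 22 6-bromo-7-methoxy-2-(2-phenylethyl)-4H-chromen-4-one, via bromo diketone 21 (not isolated)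
Conditions: NaH, THF, 65 °C; then conc. HCl, AcOH, 80 °C
Reagents that add atoms: none
Why: Claisen condensation of the acetophenone enolate with the ester gives the 1,3-diketone, and acid-catalysed cyclodehydration (the standard chromone synthesis) closes the pyranone; the aryl bromide and the methyl ether are untouched.

Step 14
Reactants: 17 butane-2,3-diacetal alcohol; 22 6-bromo-7-methoxy-2-(2-phenylethyl)-4H-chromen-4-one
Product: 23 8-O-[7-methoxy-4-oxo-2-(2-phenylethyl)-4H-chromen-6-yl] ether of 17, (5S,6S,7S,8S)
Conditions: [Pd(allyl)Cl]2 (cat.), RockPhos, Cs2CO3, toluene, 90 °C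
Reagents that add atoms: none
Why: Palladium-catalysed C–O cross-coupling of a secondary alcohol with an aryl bromide (Buchwald–Hartwig etherification), with a bulky biaryl phosphine that speeds reductive elimination over β-hydride elimination. The C8–O bond is not broken, so the configuration at C8 is retained, and the diacetal and the silyl ether tolerate carbonate base.

Step 15
Reactants: 23 protected aryl ether
Product: 24 (5S,6S,7S,8S)-5-(tert-butyldiphenylsilyloxy)-6,7-dihydroxy-8-{[7-methoxy-4-oxo-2-(2-phenylethyl)-4H-chromen-6-yl]oxy}-2-(2-phenylethyl)-5,6,7,8-tetrahydro-4H-chromen-4-one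
Conditions: CF3CO2H/H2O (9:1), CH2Cl2, 0 °C
Reagents that add atoms: none
Why: Aqueous trifluoroacetic acid hydrolyses the butane-2,3-diacetal, while the aryl ether (its C8 cation is not stabilised) and the hindered silyl ether, which shields the ionisable C5 position, should persist.

Step 16
Reactants: 24 silyl ether diol
Product: 25 (5S,6R,7S,8S)-5,6,7-trihydroxy-8-{[7-methoxy-4-oxo-2-(2-phenylethyl)-4H-chromen-6-yl]oxy}-2-(2-phenylethyl)-5,6,7,8-tetrahydro-4H-chromen-4-one (CNP0125425.2)
Conditions: Bu4NF, AcOH, THF, rt → 40 °C
Reagents that add atoms: none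
Why: Fluoride cleaves the silyl ether; buffering with acetic acid keeps the medium non-basic so that the triol does not eliminate towards the aromatic chromone.

## Compound list

1 | 3,3-diethoxyprop-1-yne | CCOC(OCC)C#C | starting material
2 | N-methoxy-N-methylacetamide | CON(C)C(C)=O | starting material
3 | 5,5-diethoxypent-3-yn-2-one | CC(=O)C#CC(OCC)OCC | intermediate
4 | (E)-5,5-diethoxy-4-(pyrrolidin-1-yl)pent-3-en-2-one | CC(=O)/C=C(/N1CCCC1)C(OCC)OCC | intermediate
5 | (Z)-5,5-diethoxy-3-iodo-4-(pyrrolidin-1-yl)pent-3-en-2-one | CC(=O)/C(I)=C(/N1CCCC1)C(OCC)OCC | intermediate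
6 | 3-phenylpropanoyl chloride | O=C(Cl)CCc1ccccc1 | starting material
7 | (Z)-1,1-diethoxy-3-iodo-8-phenyl-2-(pyrrolidin-1-yl)oct-2-ene-4,6-dione | O=C(CCc1ccccc1)CC(=O)/C(I)=C(/N1CCCC1)C(OCC)OCC | intermediate
8 | 2-(diethoxymethyl)-3-iodo-6-(2-phenylethyl)-4H-pyran-4-one | CCOC(OCC)c1oc(CCc2ccccc2)cc(=O)c1I | intermediate
9 | 2-(diethoxymethyl)-3-(hydroxymethyl)-6-(2-phenylethyl)-4H-pyran-4-one | CCOC(OCC)c1oc(CCc2ccccc2)cc(=O)c1CO | intermediate
10 | 3-[(tert-butyldiphenylsilyloxy)methyl]-2-(diethoxymethyl)-6-(2-phenylethyl)-4H-pyran-4-one | CCOC(OCC)c1oc(CCc2ccccc2)cc(=O)c1CO[Si](c1ccccc1)(c1ccccc1)C(C)(C)C | intermediate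
11 | 3-[(tert-butyldiphenylsilyloxy)methyl]-4-oxo-6-(2-phenylethyl)-4H-pyran-2-carbaldehyde | O=Cc1oc(CCc2ccccc2)cc(=O)c1CO[Si](c1ccccc1)(c1ccccc1)C(C)(C)C | intermediate
12 | (E)-hex-3-ene-2,5-dione | CC(=O)/C=C/C(C)=O | starting material
13 | 3-[(tert-butyldiphenylsilyloxy)methylidene]-2-(hydroxymethylidene)-6-(2-phenylethyl)-2,3-dihydro-4H-pyran-4-one, both oxygen groups outside | O/C=C1\OC(CCc2ccccc2)=CC(=O)/C1=C\O[Si](c1ccccc1)(c1ccccc1)C(C)(C)C | intermediate
14 | (5R,6S,7S,8S)-6,7-diacetyl-5-(tert-butyldiphenylsilyloxy)-8-hydroxy-2-(2-phenylethyl)-5,6,7,8-tetrahydro-4H-chromen-4-one | O[C@@H]1c2oc(CCc3ccccc3)cc(=O)c2[C@H](O[Si](c3ccccc3)(c3ccccc3)C(C)(C)C)[C@@H](C(C)=O)[C@@H]1C(C)=O | intermediate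
15 | (5S,6S,7R,8S)-5-(tert-butyldiphenylsilyloxy)-8-hydroxy-4-oxo-2-(2-phenylethyl)-5,6,7,8-tetrahydro-4H-chromene-6,7-diyl diacetate | O[C@@H]1c2oc(CCc3ccccc3)cc(=O)c2[C@H](O[Si](c3ccccc3)(c3ccccc3)C(C)(C)C)[C@@H](OC(C)=O)[C@@H]1OC(C)=O | intermediate
16 | (5S,6S,7S,8S)-5-(tert-butyldiphenylsilyloxy)-6,7,8-trihydroxy-2-(2-phenylethyl)-5,6,7,8-tetrahydro-4H-chromen-4-one | O[C@@H]1c2oc(CCc3ccccc3)cc(=O)c2[C@H](O[Si](c3ccccc3)(c3ccccc3)C(C)(C)C)[C@@H](O)[C@@H]1O | intermediate
17 | 6,7-O-[(2S,3S)-2,3-dimethoxybutane-2,3-diyl] acetal of 16 | O[C@@H]1c2oc(CCc3ccccc3)cc(=O)c2[C@H](O[Si](c3ccccc3)(c3ccccc3)C(C)(C)C)[C@H]3O[C@](C)(OC)[C@@](C)(OC)O[C@H]13 | intermediate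
18 | paeonol, 1-(2-hydroxy-4-methoxyphenyl)ethanone | CC(=O)c1ccc(OC)cc1O | starting material
19 | 1-(5-bromo-2-hydroxy-4-methoxyphenyl)ethanone | CC(=O)c1cc(Br)c(OC)cc1O | intermediate
20 | ethyl 3-phenylpropanoate | CCOC(=O)CCc1ccccc1 | starting material
21 | 1-(5-bromo-2-hydroxy-4-methoxyphenyl)-5-phenylpentane-1,3-dione | O=C(CCc1ccccc1)CC(=O)c1cc(Br)c(OC)cc1O | intermediate
22 | 6-bromo-7-methoxy-2-(2-phenylethyl)-4H-chromen-4-one | COc1cc2oc(CCc3ccccc3)cc(=O)c2cc1Br | intermediate
23 | 8-O-[7-methoxy-4-oxo-2-(2-phenylethyl)-4H-chromen-6-yl] ether of 17 | COc1cc2oc(CCc3ccccc3)cc(=O)c2cc1O[C@@H]1c2oc(CCc3ccccc3)cc(=O)c2[C@H](O[Si](c3ccccc3)(c3ccccc3)C(C)(C)C)[C@H]3O[C@](C)(OC)[C@@](C)(OC)O[C@H]13 | intermediate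
24 | (5S,6S,7S,8S)-5-(tert-butyldiphenylsilyloxy)-6,7-dihydroxy-8-aryloxy compound (aryl = ring A chromone) | COc1cc2oc(CCc3ccccc3)cc(=O)c2cc1O[C@@H]1c2oc(CCc3ccccc3)cc(=O)c2[C@H](O[Si](c3ccccc3)(c3ccccc3)C(C)(C)C)[C@@H](O)[C@@H]1O | intermediate
25 | (5S,6R,7S,8S)-5,6,7-trihydroxy-8-{[7-methoxy-4-oxo-2-(2-phenylethyl)-4H-chromen-6-yl]oxy}-2-(2-phenylethyl)-5,6,7,8-tetrahydro-4H-chromen-4-one | COc1cc2oc(CCc3ccccc3)cc(=O)c2cc1O[C@@H]1c2oc(CCc3ccccc3)cc(=O)c2[C@H](O)[C@@H](O)[C@@H]1O | target

## Step count and least certain steps

Total step count: 16. Longest linear sequence: 14 steps (steps 1–11 and 14–16); the ring A bromide takes 2 steps (12–13).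

**Step 8 (key step, new method).**
- What may go wrong: photorearrangement of the pyranone chromophore instead of hydrogen abstraction; E/Z photoisomerisation of dienophile 12 under the lamp, which would erode the 6,7-trans relation; poor facial selectivity if the dienol reacts unbound; and β-elimination of the adduct towards the aromatic chromone.
- Fallback: it sets out from 11 and 12 and returns at 14, and uses the ground-state version of the same bond construction. Aldehyde 11 is treated with Me3SiOTf and Et3N, which removes the γ-hydrogen of the vinylogous aldehyde and gives the bis(silyloxy) diene, 3-[(tert-butyldiphenylsilyloxy)methylidene]-6-(2-phenylethyl)-2-[(trimethylsilyloxy)methylidene]-2,3-dihydro-4H-pyran-4-one F1. Thermal Diels–Alder reaction of this 1,4-dioxygenated diene with 12 in toluene gives the 8-O-trimethylsilyl ether of 14, F2, and aqueous citric acid in THF removes the trimethylsilyl group to return 14. Without the titanium bridge neither the endo preference of the C7 acetyl group nor the facial sense is controlled, so a diastereomer separation and a resolution of 14 on a chiral stationary phase would be needed.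

**Step 14 (O-arylation).**
- What may go wrong: β-hydride elimination from the palladium alkoxide (oxidation at C8 and reduction of 22), and slow coupling of a hindered pseudoaxial alkoxide with an ortho-substituted, electron-rich bromide.
- Fallback: it sets out from 22 and 17 and returns at 23, and replaces catalysis by ligand coupling at trivalent iodine. Bromide 22 is converted with NaI, CuI and a diamine ligand into 6-iodo-7-methoxy-2-(2-phenylethyl)-4H-chromen-4-one F3. Oxidation with mCPBA and TsOH in the presence of 1,3,5-trimethoxybenzene gives [7-methoxy-4-oxo-2-(2-phenylethyl)-4H-chromen-6-yl](2,4,6-trimethoxyphenyl)iodonium tosylate F4. The sodium alkoxide of 17 (NaH, toluene, rt) should then take the ring A aryl group from F4, again with retention at C8, to give 23.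

**Step 11 (selective diacetal).**
- What may go wrong: acetalisation of the cis-7,8 pair instead of the 6,7 pair, because the locked 6,7-diequatorial form pushes the bulky O5 silyl ether against the C4 carbonyl; also solvolysis at C5 in acidic methanol.
- Fallback: it sets out from 15 and returns at 25, using a temporary ether on O8 and silyl ethers on O6 and O7.
  - Diacetate 15 is alkylated with 4-methoxybenzyl trichloroacetimidate and catalytic La(OTf)3 to give the 8-O-(4-methoxybenzyl) diacetate F5.
  - K2CO3 in MeOH gives the 6,7-diol F6, and t-BuMe2SiOTf with 2,6-lutidine gives the 6,7-bis(tert-butyldimethylsilyl) ether F7.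
  - DDQ in wet CH2Cl2 frees O8 to give alcohol F8, which is arylated with 22 under the conditions of step 14 to give the trisilyl aryl ether F9.
  - Bu4NF/AcOH removes all three silyl groups and gives 25.

**Step 9 (twofold Baeyer–Villiger oxidation).**
- What may go wrong: slow oxygen insertion at the hindered C6 ketone, during which the free β-hydroxy ketone undergoes retro-aldol cleavage or β-elimination, or C6/C7 epimerise.
- Fallback: it sets out from 14 and returns at 15, and removes the free hydroxyl so that a stronger peracid can be used. Et3SiCl and imidazole give the 8-O-triethylsilyl ether of 14, F10. CF3CO3H (from (CF3CO)2O and urea–H2O2) with Na2HPO4 gives the 8-O-triethylsilyl diacetate F11. HF·pyridine in THF/pyridine removes only the triethylsilyl group and returns 15.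

**Step 4 (acylation and ring closure).**
- What may go wrong: transfer or loss of iodine from the enaminone carbon during the acidic ring closure, O-acylation of the enolate, or ketene formation from 6.
- Fallback: it sets out from 1 and returns at 8, and closes the ring by electrophilic iodocyclisation instead.
  - Commercial methyl 3-oxo-5-phenylpentanoate F12 is converted with HC(OMe)3 and acid into methyl (E)-3-methoxy-5-phenylpent-2-enoate F13.
  - Saponification gives (E)-3-methoxy-5-phenylpent-2-enoic acid F14, and oxalyl chloride gives (E)-3-methoxy-5-phenylpent-2-enoyl chloride F15.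
  - Acyl Sonogashira coupling of F15 with 1 (PdCl2(PPh3)2, CuI, Et3N) gives (E)-1,1-diethoxy-6-methoxy-8-phenyloct-5-en-2-yn-4-one F16.
  - ICl in CH2Cl2 closes F16 to 8 by 6-endo attack of the ether oxygen and loss of the methyl group. This works only after the push-pull enol ether has isomerised to its Z form, which traces of acid in the reagent are expected to bring about.

## Further compounds

F1 | step 8 | 3-[(tert-butyldiphenylsilyloxy)methylidene]-6-(2-phenylethyl)-2-[(trimethylsilyloxy)methylidene]-2,3-dihydro-4H-pyran-4-one | C[Si](C)(C)O/C=C1\OC(CCc2ccccc2)=CC(=O)/C1=C\O[Si](c1ccccc1)(c1ccccc1)C(C)(C)C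
F2 | step 8 | 8-O-trimethylsilyl ether of 14 | C[Si](C)(C)O[C@@H]1c2oc(CCc3ccccc3)cc(=O)c2[C@H](O[Si](c3ccccc3)(c3ccccc3)C(C)(C)C)[C@@H](C(C)=O)[C@@H]1C(C)=O
F3 | step 14 | 6-iodo-7-methoxy-2-(2-phenylethyl)-4H-chromen-4-one | COc1cc2oc(CCc3ccccc3)cc(=O)c2cc1I
F4 | step 14 | [7-methoxy-4-oxo-2-(2-phenylethyl)-4H-chromen-6-yl](2,4,6-trimethoxyphenyl)iodonium 4-methylbenzenesulfonate | COc1cc(OC)c([I+]c2cc3c(=O)cc(CCc4ccccc4)oc3cc2OC)c(OC)c1.Cc1ccc(S(=O)(=O)[O-])cc1
F5 | step 11 | 8-O-(4-methoxybenzyl) ether of 15 | COc1ccc(CO[C@@H]2c3oc(CCc4ccccc4)cc(=O)c3[C@H](O[Si](c3ccccc3)(c3ccccc3)C(C)(C)C)[C@@H](OC(C)=O)[C@@H]2OC(C)=O)cc1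
F6 | step 11 | 8-O-(4-methoxybenzyl) ether of 16 | COc1ccc(CO[C@@H]2c3oc(CCc4ccccc4)cc(=O)c3[C@H](O[Si](c3ccccc3)(c3ccccc3)C(C)(C)C)[C@@H](O)[C@@H]2O)cc1
F7 | step 11 | 6,7-bis(tert-butyldimethylsilyl) ether of F6 | COc1ccc(CO[C@@H]2c3oc(CCc4ccccc4)cc(=O)c3[C@H](O[Si](c3ccccc3)(c3ccccc3)C(C)(C)C)[C@@H](O[Si](C)(C)C(C)(C)C)[C@@H]2O[Si](C)(C)C(C)(C)C)cc1
F8 | step 11 | 6,7-bis(tert-butyldimethylsilyl) ether of 16, 8-OH free | O[C@@H]1c2oc(CCc3ccccc3)cc(=O)c2[C@H](O[Si](c3ccccc3)(c3ccccc3)C(C)(C)C)[C@@H](O[Si](C)(C)C(C)(C)C)[C@@H]1O[Si](C)(C)C(C)(C)C
F9 | step 11 | 6,7-bis(tert-butyldimethylsilyl) ether of 24 | COc1cc2oc(CCc3ccccc3)cc(=O)c2cc1O[C@@H]1c2oc(CCc3ccccc3)cc(=O)c2[C@H](O[Si](c3ccccc3)(c3ccccc3)C(C)(C)C)[C@@H](O[Si](C)(C)C(C)(C)C)[C@@H]1O[Si](C)(C)C(C)(C)C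
F10 | step 9 | 8-O-triethylsilyl ether of 14 | CC[Si](CC)(CC)O[C@@H]1c2oc(CCc3ccccc3)cc(=O)c2[C@H](O[Si](c3ccccc3)(c3ccccc3)C(C)(C)C)[C@@H](C(C)=O)[C@@H]1C(C)=O
F11 | step 9 | 8-O-triethylsilyl ether of 15 | CC[Si](CC)(CC)O[C@@H]1c2oc(CCc3ccccc3)cc(=O)c2[C@H](O[Si](c3ccccc3)(c3ccccc3)C(C)(C)C)[C@@H](OC(C)=O)[C@@H]1OC(C)=O
F12 | step 4 | methyl 3-oxo-5-phenylpentanoate | COC(=O)CC(=O)CCc1ccccc1
F13 | step 4 | methyl (E)-3-methoxy-5-phenylpent-2-enoate | CO/C(CCc1ccccc1)=C/C(=O)OC
F14 | step 4 | (E)-3-methoxy-5-phenylpent-2-enoic acid | CO/C(CCc1ccccc1)=C/C(=O)O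
F15 | step 4 | (E)-3-methoxy-5-phenylpent-2-enoyl chloride | CO/C(CCc1ccccc1)=C/C(=O)Cl
F16 | step 4 | (E)-1,1-diethoxy-6-methoxy-8-phenyloct-5-en-2-yn-4-one | CCOC(OCC)C#CC(=O)/C=C(/OC)CCc1ccccc1
A1 | alternative 1 | cis-7,8-dihydroxy-7,8-dihydro-2-(2-phenylethyl)chromen-4-one | O[C@@H]1c2oc(CCc3ccccc3)cc(=O)c2C=C[C@@H]1O
A2 | alternative 1 | 2-(2-phenylethyl)chromen-4-one | O=c1cc(CCc2ccccc2)oc2ccccc12
A3 | alternative 2 | 6,7-bis(methoxymethyl) ether of 25 | COc1cc2oc(CCc3ccccc3)cc(=O)c2cc1O[C@@H]1c2oc(CCc3ccccc3)cc(=O)c2[C@H](O)[C@@H](OCOC)[C@@H]1OCOC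
A4 | alternative 2 | open-chain iodo aldehyde, 4-aryloxy-4-[3-iodo-4-oxo-6-(2-phenylethyl)-4H-pyran-2-yl]-2,3-bis(methoxymethoxy)butanal | COc1cc2oc(CCc3ccccc3)cc(=O)c2cc1O[C@H](c1oc(CCc2ccccc2)cc(=O)c1I)[C@@H](OCOC)[C@H](OCOC)C=O
A5 | alternative 3 | cis-8-aryloxy-5-(tert-butyldimethylsilyloxy)-5,8-dihydro-2-(2-phenylethyl)chromen-4-one | COc1cc2oc(CCc3ccccc3)cc(=O)c2cc1O[C@@H]1c2oc(CCc3ccccc3)cc(=O)c2[C@H](O[Si](C)(C)C(C)(C)C)C=C1
A6 | alternative 3 | diene with a 1-aryloxyallyl group at C2 and a 1-(tert-butyldimethylsilyloxy)allyl group at C3 of 6-(2-phenylethyl)-4H-pyran-4-one | COc1cc2oc(CCc3ccccc3)cc(=O)c2cc1O[C@@H](C=C)c1oc(CCc2ccccc2)cc(=O)c1[C@H](O[Si](C)(C)C(C)(C)C)C=C
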